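## The problem

The target is an eremophilane: a trans-fused decalin (C5 β-methyl, C10 α-hydrogen) with seven stereocentres (C3, C4, C5, C7, C8, C9, C10). Ring A holds the hardest carbon array, the quaternary C5 next to C4, both methyl-bearing and cis, flanked by the C3 oxygen and the ring-fusion C10–H. Ring B carries three contiguous centres: the equatorial 7α-isopropenyl group, the free axial 8α-hydroxyl and the equatorial 9α-ester. Once the trans-decalin chair exists, C7 (enolisable next to a C8 ketone, equatorial by equilibration) and C8 (hydride from the equatorial side) can be set by the ring; C9 cannot, so it has to come first and is then the one centre that can steer all the others. The two (Z)-hex-2-enoates isomerise and accept nucleophiles, the isopropenyl group slips into conjugation next to a ketone and is lost on hydrogenation, and the cis 8-hydroxy-9-ester can undergo acyl migration, so the esters belong at the very end. Three secondary hydroxyls must be told apart: C3 and C9 acylated, C8 left free. The enabling feature is ring A itself: C3–O, C4–CH3, C5(CH3) and C10–H on a cyclohexane are the retron of a [4+2] cycloaddition between a 1-oxydiene (C10=C1–C2=C3–O) and an (E)-β-methyl enal (C4=C5, C15 as CHO), with C6–C9 as a tether that becomes ring B.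

## Retrosynthesis

**Ester side chains (31 from 30).** No skeletal bond is cut; the two (Z)-alkenes of 31 are traced to the alkynes of bis(hex-2-ynoate) 30. Direct use of (Z)-hex-2-enoic acid is avoided because nucleophilic acylation catalysts and phosphines isomerise Z-enoates. The alkyne has no geometry to lose, and hex-2-ynoic acid 28 is acidic enough to be a good Mitsunobu partner. The forward step must reduce two ynoates without touching the isopropenyl group.

**C3–O and C9–O (30 from 29 from 27 and 28).** The C3–O bond is cut with inversion, because the cycloaddition below delivers the 3β (axial) oxygen while the target needs 3α. The C9–O bond is cut with retention. Acylating C9 first on triol 27 uses the only unhindered equatorial hydroxyl; the later Mitsunobu step then meets a C8 hydroxyl that is flanked on both sides. The precursor 27 is a plain triol; the forward steps need site selectivity among three secondary alcohols.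

**C8–H and C7–C11 (27 from 26 from 25 from 22 and 23).** Making C8 a ketone removes one stereocentre and makes C7 enolisable, so the isopropenyl group can be cut off as 2-bromopropene 23 (palladium-catalysed enolate alkenylation). An aldol with acetone and dehydration would favour the conjugated isopropylidene isomer, and a cuprate would need an enone at the wrong carbon. Ketone 22 has lost three carbons and two stereocentres. The forward steps need enolisation toward C7 and not C9, no migration of the new alkene, and hydride attack from the equatorial side.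

**Functional-group adjustments (22 from 21 from 20 from 16).** The C1=C2 alkene, the dithiane at C8 and the C15 aldehyde of cycloadduct 16 are the marks left by the ring-forming step. The aldehyde goes first because a β-silyloxy aldehyde eliminates easily. Sulfur goes before the hydrogenation because it poisons the catalyst, and the hydrogenation goes before the isopropenyl group exists.

**C5–C10 and C3–C4 (16 from 15).** Both rings are opened at once by a retro-[4+2], giving the acyclic (E,E,E)-trienal 15 with a single stereocentre (C9). This cut is preferred over any stepwise annulation because it sets C4, C5 and C10, and C3 provisionally, from alkene geometry and one carbinol. The dithiane at C8 masks the ketone, prevents enolisation of C9 and helps the tether to fold. The forward reaction must be endo-selective (trans fusion) and face-selective under C9 control.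

**Enal unveiling and C9 configuration (15 from 14 from 13 from 12 from 11 from 10).** The enal is oxidised up last from an allylic alcohol. The C15 oxygen is carried as a pivalate because the silyl dienol ether tolerates neither acid nor fluoride, and a pivalate can be removed by hydride. C9 is set by oxazaborolidine-catalysed reduction of dienone 11, where a fully substituted dithianyl carbon faces a planar dienyl group.

**C8–C9 (9 from 5 and 7).** The carbinol is cut next to the dithiane into a 2-lithiodithiane and an aldehyde. The aldehyde partner 7 brings C9, C10, C1, C2, C3 and the C3 oxygen with both diene double bonds already (E). The forward step needs 1,2-addition to a dienal.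

**Building blocks (5 from 4 from 3 from 1; 7 from 6).** The C4–C8 chain with its (E)-trisubstituted alkene is the head of geraniol, so geranyl acetate 1 gives it by cleavage of the distal alkene. This avoids the E/Z mixture of an olefination on a methyl ketone. Aldehyde 7 is one silylation away from glutaconaldehyde potassium salt 6.

## Roads not taken

Alternative 1: The cut is at C5–C6 and C4–C15 on a preformed ring A. Enone A1 would take up a vinylcopper reagent at C5 and the resulting enolate would be methylated at C4, giving cyclohexanone A2 in one pot. The merit is real: the vicinal C4/C5 pair, including the quaternary carbon, is set by a well-known conjugate addition and enolate trapping, each anti to its neighbour, under control of the C10 stereocentre. The C3 ketone of A2 could also give the equatorial 3α-alcohol by thermodynamically controlled reduction, with no inversion step; in that respect it is better than the chosen plan. Its weak points are that copper addition to a β,β-disubstituted enone next to a substituted C10 is slow, and that no ring is formed. A2 has neither the C8/C9 oxygens nor the C7 isopropenyl group, and direct metathesis of its vinyl and methallyl groups would close a five-membered ring. Ring B and its three contiguous stereocentres would therefore need several more C–C bond formations and oxidations. The chosen plan sets against the convenient C3 ketone of A2 the closure of both rings and three permanent stereocentres in one step.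

Alternative 2: The cut is the C8–C9 bond. SmI2 would couple the two aldehyde groups of dialdehyde A3 in a pinacol reaction, closing ring B and giving the cis-8,9-diol A4 directly. This is the best of the three for ring B: the cis-diol arises from samarium chelation, the 8α,9α isomer avoids a syn-axial clash with the C5 methyl, C3 is already α, and the end-game from A4 needs neither a ketone alkenylation nor a Mitsunobu inversion. The price is paid before the key step. A3 must already hold ring A with C3, C4, C5 and C10 set, and its C7 carries both an aldehyde and the isopropenyl group, an arrangement that readily epimerises and conjugates. The C10 aldehyde also puts the ring-fusion centre at risk. The quaternary-carbon problem is simply moved upstream. The chosen plan has a longer end-game than A4 would need, but it makes the ring A array that Alternative 2 presupposes.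

Alternative 3: The cut is the C7–C8 bond. Me2AlCl would promote a carbonyl-ene reaction between the C8 aldehyde of A5 and its C5 prenyl group, closing ring B and producing the isopropenyl group and the C8 carbinol together in A6. On the C7 question this is better than the chosen plan: the isopropenyl group is formed directly as the unconjugated isomer (citronellal-to-isopulegol logic) and no palladium-catalysed enolate alkenylation is needed. The weak points are that the ene reaction gives the trans, diequatorial arrangement, so A6 is the 8β epimer and needs oxidation and bulky-hydride reduction. A5 is also an α-silyloxy aldehyde that can chelate the Lewis acid and epimerise at C9. Like A3, A5 presupposes a ring A with four stereocentres and a prenyl-bearing quaternary C5. The chosen plan accepts a late alkenylation at C7 and gains the whole bicyclic core from an acyclic chain with one stereocentre.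

Key step: step 12

Assumption (remark on the chemistry): eremophilane numbering is used for all bicyclic compounds (ring A = C1–C5 and C10; ring B = C5–C10; C14 on C5, C15 on C4, C11–C13 the isopropenyl group), β is the face of the C5 methyl group, and commercial geranyl acetate is taken as the pure (2E) isomer.

## Steps

Step 1
Reactants: 1 geranyl acetate [(2E)-3,7-dimethylocta-2,6-dien-1-yl acetate]
Product: 3 (2E)-3-methyl-6-oxohex-2-en-1-yl acetate, via ozonide 2 (not isolated)
Conditions: O3 (1 equiv, Sudan Red 7B end point), CH2Cl2/pyridine, −78 °C; then Me2S, −78 °C to rt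
Reagents that add atoms: ozone, [O-][O+]=O
Why: Electrophilic ozone adds to the electron-rich 6,7-alkene much faster than to the 2,3-alkene deactivated by the allylic acetate, and reduction of ozonide 2 gives the aldehyde (ozonolysis); the (E)-alkene that becomes C4=C5 is carried over from geraniol untouched.

Step 2
Reactants: 3 (2E)-3-methyl-6-oxohex-2-en-1-yl acetate
Product: 4 (2E)-5-(1,3-dithian-2-yl)-3-methylpent-2-en-1-yl acetate
Conditions: propane-1,3-dithiol, BF3·OEt2 (cat.), CH2Cl2, −20 to 0 °C
Reagents that add atoms: propane-1,3-dithiol, SCCCS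
Why: Lewis-acid-catalysed dithioacetalisation of an aliphatic aldehyde; the allylic acetate and the trisubstituted alkene are inert at low temperature, and the dithiane both masks the future C8 ketone and makes C8 a latent nucleophile.

Step 3
Reactants: 4 (2E)-5-(1,3-dithian-2-yl)-3-methylpent-2-en-1-yl acetate
Product: 5 (2E)-5-(1,3-dithian-2-yl)-3-methylpent-2-en-1-ol
Conditions: K2CO3 (cat.), MeOH, rt
Reagents that add atoms: none
Why: Base-catalysed transesterification frees the allylic alcohol, so that no ester is present when the organolithium is made.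

Step 4
Reactants: 6 glutaconaldehyde potassium salt
Product: 7 (2E,4E)-5-[(tert-butyldimethylsilyl)oxy]penta-2,4-dienal
Conditions: TBSCl, DMF, 0 °C to rt
Reagents that add atoms: tert-butyldimethylsilyl chloride, CC(C)(C)[Si](C)(C)Cl
Why: O-Silylation of the vinylogous carboxylate at its oxygen terminus; the all-trans salt should give the (2E,4E)-silyloxydienal, which holds C9, C10, C1, C2, C3 and the C3 oxygen.

Step 5
Reactants: 5 (2E)-5-(1,3-dithian-2-yl)-3-methylpent-2-en-1-ol; 7 (2E,4E)-5-[(tert-butyldimethylsilyl)oxy]penta-2,4-dienal
Product: 9 racemic (2E,4E)-5-[(tert-butyldimethylsilyl)oxy]-1-{2-[(3E)-5-hydroxy-3-methylpent-3-en-1-yl]-1,3-dithian-2-yl}penta-2,4-dien-1-ol, via dilithio dithiane 8 (not isolated)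
Conditions: n-BuLi (2.1 equiv), THF, −30 °C, 3 h; then 7, −78 °C; pH 7 buffer
Reagents that add atoms: none
Why: Corey–Seebach umpolung: the first equivalent of n-BuLi forms the lithium alkoxide and the second metalates C2 of the dithiane; the 2-lithiodithiane should add 1,2 to the aldehyde of 7 at −78 °C and form C8–C9, giving a racemic carbinol at this stage.

Step 6
Reactants: 9 racemic diol from step 5
Product: 10 racemic (2E)-5-{2-[(2E,4E)-5-[(tert-butyldimethylsilyl)oxy]-1-hydroxypenta-2,4-dien-1-yl]-1,3-dithian-2-yl}-3-methylpent-2-en-1-yl pivalate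
Conditions: pivaloyl chloride (1.05 equiv), pyridine, CH2Cl2, 0 °C
Reagents that add atoms: pivaloyl chloride, CC(C)(C)C(Cl)=O
Why: Acylation of the unhindered primary allylic hydroxyl; the secondary carbinol next to the fully substituted dithiane carbon reacts far more slowly, so one equivalent should give the mono-ester.

Step 7
Reactants: 10 racemic hydroxy pivalate
Product: 11 (2E)-5-{2-[(2E,4E)-5-[(tert-butyldimethylsilyl)oxy]penta-2,4-dienoyl]-1,3-dithian-2-yl}-3-methylpent-2-en-1-yl pivalate
Conditions: MnO2 (excess), CH2Cl2, rt
Reagents that add atoms: none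
Why: MnO2 oxidises allylic (here dienylic) alcohols under neutral conditions and leaves the dithiane sulfur atoms, the silyl dienol ether and the pivalate alone.

Step 8
Reactants: 11 dienone pivalate
Product: 12 (2E)-5-{2-[(1S,2E,4E)-5-[(tert-butyldimethylsilyl)oxy]-1-hydroxypenta-2,4-dien-1-yl]-1,3-dithian-2-yl}-3-methylpent-2-en-1-yl pivalate
Conditions: (R)-2-methyl-CBS-oxazaborolidine [(R)-1-methyl-3,3-diphenyltetrahydro-1H,3H-pyrrolo[1,2-c][1,3,2]oxazaborole] (0.3 equiv), catecholborane, toluene/CH2Cl2, −78 to −40 °C
Reagents that add atoms: none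
Why: Corey–Bakshi–Shibata reduction: the ketone binds to the catalyst boron anti to its larger substituent, here the fully substituted dithianyl carbon, with the planar dienyl arm as the small group, so the (R)-catalyst should give the (S)-carbinol (C9, later 9α); catecholborane reduces 1,2 and spares the pivalate and the enol ether.

Step 9
Reactants: 12 (S)-hydroxy pivalate
Product: 13 (2E)-5-{2-[(1S,2E,4E)-1,5-bis[(tert-butyldimethylsilyl)oxy]penta-2,4-dien-1-yl]-1,3-dithian-2-yl}-3-methylpent-2-en-1-yl pivalate
Conditions: TBSOTf, 2,6-lutidine (excess), CH2Cl2, −78 °C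
Reagents that add atoms: tert-butyldimethylsilyl trifluoromethanesulfonate, CC(C)(C)[Si](C)(C)OS(=O)(=O)C(F)(F)F
Why: Silyl triflate silylation of a hindered secondary alcohol; excess 2,6-lutidine keeps the medium non-acidic, so the ionisable dienyl carbinol and the dienol ether survive.

Step 10
Reactants: 13 bis-silyl pivalate
Product: 14 (2E)-5-{2-[(1S,2E,4E)-1,5-bis[(tert-butyldimethylsilyl)oxy]penta-2,4-dien-1-yl]-1,3-dithian-2-yl}-3-methylpent-2-en-1-ol
Conditions: i-Bu2AlH (2.5 equiv), CH2Cl2, −78 °C; aqueous potassium sodium tartrate
Reagents that add atoms: none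
Why: Reductive cleavage of the pivalate by i-Bu2AlH uses neither acid, fluoride nor alkoxide, the three conditions that would destroy the silyl dienol ether.

Step 11
Reactants: 14 allylic alcohol
Product: 15 (2E)-5-{2-[(1S,2E,4E)-1,5-bis[(tert-butyldimethylsilyl)oxy]penta-2,4-dien-1-yl]-1,3-dithian-2-yl}-3-methylpent-2-enal
Conditions: MnO2 (excess), CH2Cl2, rt
Reagents that add atoms: none
Why: Allylic oxidation with MnO2 should give the (E)-enal without touching sulfur or the dienol ether and without E/Z isomerisation, as in the oxidation of geraniol to geranial.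

Step 12
Reactants: 15 (E,E,E)-trienal
Product: 16 3β,9α-bis(tert-butyldimethylsilyloxy)-8,8-(propane-1,3-diyldithio)-11,12,13-trinoreremophil-1-en-15-al (4β-CHO, 5β-CH3, 10α-H, trans-fused)
Conditions: toluene (0.005 M), BHT, N,O-bis(trimethylsilyl)acetamide (0.2 equiv), 155 °C, sealed silylated glass tube
Reagents that add atoms: none
Why: Thermal, concerted but asynchronous [4+2] cycloaddition of the type 1 intramolecular Diels–Alder class (1,7,9-decatriene with a terminally activated (E)-dienophile giving a trans-fused decalin): the electron-rich diene terminus C10 bonds to the enal β-carbon C5 and C3 bonds to C4. Ring A is closed by the cycloaddition itself as a cyclohexene (C10–C1=C2–C3–C4–C5), and ring B is closed in the fused mode by the C5–C10 bond with the four-atom tether C6–C9 folded as a chair. C4 and C5 become cis (C15 as CHO and C14 both β) because the (E)-enal adds suprafacially. C3 becomes β, cis to the aldehyde, through the aldehyde-endo approach to the (E)-enol ether terminus. The trans ring fusion (5β-CH3, 10α-H) follows from the same aldehyde-endo, tether-chair transition state. The absolute sense is set by C9: its silyl ether sits equatorial on the chair tether, which avoids A(1,3) strain with C1–H and fixes the diene face. The step needs endo and π-facial selectivity; these should be secured by the (E,E,E) geometry, the single C9 stereocentre and the gem-dithio group at C8, while the donor diene compensates for the hindered β,β-disubstituted dienophile. Acid-free conditions keep the silyl dienol ether intact.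

Step 13
Reactants: 16 cycloadduct aldehyde
Product: 17 N-tosylhydrazone of 16 at C15
Conditions: p-toluenesulfonyl hydrazide, THF, rt
Reagents that add atoms: p-toluenesulfonyl hydrazide, Cc1ccc(cc1)S(=O)(=O)NN
Why: Condensation of the aldehyde with the hydrazide under near-neutral conditions; it removes at once the β-silyloxy aldehyde, which is prone to E1cB loss of the C3 silyloxy group.

Step 14
Reactants: 17 tosylhydrazone
Product: 20 3β,9α-bis(tert-butyldimethylsilyloxy)-8,8-(propane-1,3-diyldithio)-11,12,13-trinoreremophil-1-ene, via N-boryl tosylhydrazine 18 (not isolated), via alkyl diazene 19 (not isolated)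
Conditions: catecholborane, CHCl3, 0 °C to rt; then NaOAc·3H2O, reflux
Reagents that add atoms: none
Why: Kabalka variant of the Caglioti reduction: catecholborane hydroborates the C=N bond, acetate-induced loss of sulfinate gives the alkyl diazene, and loss of N2 leaves C15 as a methyl group; no carbanion or carbocation is formed, so C4 and the neighbouring silyl ether are untouched.

Step 15
Reactants: 20 C15-methyl dithiane
Product: 21 3β,9α-bis(tert-butyldimethylsilyloxy)-11,12,13-trinoreremophil-1-en-8-one
Conditions: PhI(OCOCF3)2, NaHCO3, MeCN/H2O 9:1, 0 °C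
Reagents that add atoms: water, O
Why: Oxidative dithiane hydrolysis with a hypervalent iodine reagent (sulfur oxidation, then attack of water on the thionium ion) is fast even for hindered dithianes; the bicarbonate buffer protects the silyl ethers and keeps the α-silyloxy ketone from epimerising.

Step 16
Reactants: 21 enone-free Δ1 ketone
Product: 22 3β,9α-bis(tert-butyldimethylsilyloxy)-11,12,13-trinoreremophilan-8-one
Conditions: H2 (1 atm), Pd/C, EtOAc, rt
Reagents that add atoms: none
Why: Heterogeneous hydrogenation of the cis-disubstituted C1=C2 bond creates no stereocentre; it is placed after sulfur removal (catalyst poison) and before the isopropenyl group exists.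

Step 17
Reactants: 22 saturated C8 ketone; 23 2-bromopropene
Product: 25 3β,9α-bis(tert-butyldimethylsilyloxy)eremophil-11-en-8-one (7α-isopropenyl, 7β-H), via lithium enolate 24 (not isolated)
Conditions: LiN(SiMe3)2 (2.0 equiv), THF, −78 °C; then 23, Pd2(dba)3 (2.5 mol%), P(t-Bu)3 (6 mol%), toluene/THF, rt; AcOH quench at −78 °C
Reagents that add atoms: none
Why: Palladium-catalysed ketone α-alkenylation: kinetic deprotonation at the C7 methylene (C9–H is tertiary and shielded by its silyl ether), oxidative addition of 23 to zerovalent palladium, enolate transfer and C–C reductive elimination. C7 should settle through the enolate as the equatorial 7α epimer, because an axial isopropenyl group would be syn-axial to the C5 methyl, and the cold acidic quench protonates the product enolate at C7 and keeps the alkene out of conjugation.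

Step 18
Reactants: 25 7α-isopropenyl ketone
Product: 26 3β,9α-bis(tert-butyldimethylsilyloxy)eremophil-11-en-8α-ol
Conditions: LiBH(s-Bu)3, THF, −78 °C; H2O
Reagents that add atoms: none
Why: The bulky borohydride should attack the chair ketone from the equatorial direction, because the axial α-face path is blocked by the axial hydrogens at C6 and C10; this gives the axial 8α-alcohol, cis to both equatorial neighbours.

Step 19
Reactants: 26 bis-silyl 8α-alcohol
Product: 27 eremophil-11-ene-3β,8α,9α-triol
Conditions: Bu4NF (excess), THF, 50 °C
Reagents that add atoms: none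
Why: Fluoride cleaves both silyl ethers through Si–F bond formation; the hindered axial 3-silyl ether needs warming, and the triol has no base-sensitive group.

Step 20
Reactants: 27 triol; 28 hex-2-ynoic acid
Product: 29 9-O-(hex-2-ynoyl)eremophil-11-ene-3β,8α,9α-triol
Conditions: 28 (1.1 equiv), DCC, DMAP (5 mol%), CH2Cl2, −20 to 0 °C
Reagents that add atoms: none
Why: Steglich esterification under kinetic control: the equatorial C9 hydroxyl is the most accessible, the axial C3 hydroxyl is syn-axial to the C5 methyl and the axial C8 hydroxyl is flanked on both sides, so one equivalent at low temperature should acylate C9 only.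

Step 21
Reactants: 29 9-mono-ynoate; 28 hex-2-ynoic acid
Product: 30 3α,9α-bis(hex-2-ynoyloxy)eremophil-11-en-8α-ol
Conditions: PPh3, DIAD (betaine preformed), 28, toluene, 0 °C to rt
Reagents that add atoms: none
Why: Mitsunobu esterification with SN2 inversion: the axial 3β-oxyphosphonium group is displaced from the open α-face by the carboxylate of an acid of pKa about 2.6, giving the equatorial 3α-ester. The doubly flanked C8 hydroxyl should not compete, and preforming the betaine keeps free PPh3 away from the ynoates.

Step 22
Reactants: 30 bis(hex-2-ynoate)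
Product: 31 3α,9α-bis[(2Z)-hex-2-enoyloxy]eremophil-11-en-8α-ol (CNP0420276.1)
Conditions: H2 (1 atm), Pd/CaCO3 poisoned with Pb(OAc)2, quinoline, EtOAc, rt
Reagents that add atoms: none
Why: Lindlar semi-hydrogenation: syn-addition of hydrogen on lead-poisoned palladium should stop at the (Z)-alkene for both ynoates; the 1,1-disubstituted isopropenyl alkene is not reduced under these conditions, and quinoline suppresses over-reduction and Z/E isomerisation.

## Compound list

1 | geranyl acetate [(2E)-3,7-dimethylocta-2,6-dien-1-yl acetate] | CC(C)=CCC/C(C)=C/COC(C)=O | starting material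
2 | ozonide of 1 at the 6,7-alkene [(2E)-5-(5,5-dimethyl-1,2,4-trioxolan-3-yl)-3-methylpent-2-en-1-yl acetate] | CC1(C)OOC(CC/C(C)=C/COC(C)=O)O1 | intermediate
3 | (2E)-3-methyl-6-oxohex-2-en-1-yl acetate | O=CCC/C(C)=C/COC(C)=O | intermediate
4 | (2E)-5-(1,3-dithian-2-yl)-3-methylpent-2-en-1-yl acetate | CC(=O)OC/C=C(\C)CCC1SCCCS1 | intermediate
5 | (2E)-5-(1,3-dithian-2-yl)-3-methylpent-2-en-1-ol | OC/C=C(\C)CCC1SCCCS1 | intermediate
6 | glutaconaldehyde potassium salt [potassium (1E,3E)-5-oxopenta-1,3-dien-1-olate] | [K+].[O-]/C=C/C=C/C=O | starting material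
7 | (2E,4E)-5-[(tert-butyldimethylsilyl)oxy]penta-2,4-dienal | O=C/C=C/C=C/O[Si](C)(C)C(C)(C)C | intermediate
8 | O,C-dilithio derivative of 5 (lithium alkoxide, 2-lithio-1,3-dithiane) | [Li]OC/C=C(\C)CCC1([Li])SCCCS1 | intermediate
9 | racemic (2E,4E)-5-[(tert-butyldimethylsilyl)oxy]-1-{2-[(3E)-5-hydroxy-3-methylpent-3-en-1-yl]-1,3-dithian-2-yl}penta-2,4-dien-1-ol | OC/C=C(\C)CCC1(SCCCS1)C(O)/C=C/C=C/O[Si](C)(C)C(C)(C)C | intermediate
10 | racemic (2E)-5-{2-[(2E,4E)-5-[(tert-butyldimethylsilyl)oxy]-1-hydroxypenta-2,4-dien-1-yl]-1,3-dithian-2-yl}-3-methylpent-2-en-1-yl pivalate | CC(C)(C)C(=O)OC/C=C(\C)CCC1(SCCCS1)C(O)/C=C/C=C/O[Si](C)(C)C(C)(C)C | intermediate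
11 | (2E)-5-{2-[(2E,4E)-5-[(tert-butyldimethylsilyl)oxy]penta-2,4-dienoyl]-1,3-dithian-2-yl}-3-methylpent-2-en-1-yl pivalate | CC(C)(C)C(=O)OC/C=C(\C)CCC1(SCCCS1)C(=O)/C=C/C=C/O[Si](C)(C)C(C)(C)C | intermediate
12 | (2E)-5-{2-[(1S,2E,4E)-5-[(tert-butyldimethylsilyl)oxy]-1-hydroxypenta-2,4-dien-1-yl]-1,3-dithian-2-yl}-3-methylpent-2-en-1-yl pivalate | CC(C)(C)C(=O)OC/C=C(\C)CCC1(SCCCS1)[C@@H](O)/C=C/C=C/O[Si](C)(C)C(C)(C)C | intermediate
13 | (2E)-5-{2-[(1S,2E,4E)-1,5-bis[(tert-butyldimethylsilyl)oxy]penta-2,4-dien-1-yl]-1,3-dithian-2-yl}-3-methylpent-2-en-1-yl pivalate | CC(C)(C)C(=O)OC/C=C(\C)CCC1(SCCCS1)[C@@H](O[Si](C)(C)C(C)(C)C)/C=C/C=C/O[Si](C)(C)C(C)(C)C | intermediate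
14 | (2E)-5-{2-[(1S,2E,4E)-1,5-bis[(tert-butyldimethylsilyl)oxy]penta-2,4-dien-1-yl]-1,3-dithian-2-yl}-3-methylpent-2-en-1-ol | OC/C=C(\C)CCC1(SCCCS1)[C@@H](O[Si](C)(C)C(C)(C)C)/C=C/C=C/O[Si](C)(C)C(C)(C)C | intermediate
15 | (2E)-5-{2-[(1S,2E,4E)-1,5-bis[(tert-butyldimethylsilyl)oxy]penta-2,4-dien-1-yl]-1,3-dithian-2-yl}-3-methylpent-2-enal | O=C/C=C(\C)CCC1(SCCCS1)[C@@H](O[Si](C)(C)C(C)(C)C)/C=C/C=C/O[Si](C)(C)C(C)(C)C | intermediate
16 | 3β,9α-bis(tert-butyldimethylsilyloxy)-8,8-(propane-1,3-diyldithio)-11,12,13-trinoreremophil-1-en-15-al (4β-CHO, 5β-CH3, 10α-H) | C1C[C@]2(C)[C@@H](C=O)[C@@H](O[Si](C)(C)C(C)(C)C)C=C[C@H]2[C@H](O[Si](C)(C)C(C)(C)C)C13SCCCS3 | intermediate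
17 | (E)-N-tosylhydrazone of 16 at C15 | C1C[C@]2(C)[C@@H](/C=N/NS(=O)(=O)c3ccc(C)cc3)[C@@H](O[Si](C)(C)C(C)(C)C)C=C[C@H]2[C@H](O[Si](C)(C)C(C)(C)C)C14SCCCS4 | intermediate
18 | N-(1,3,2-benzodioxaborol-2-yl)-N-alkyl-N′-tosylhydrazine from 17 (C15 as CH2–N) | C1C[C@]2(C)[C@@H](CN(B3Oc5ccccc5O3)NS(=O)(=O)c3ccc(C)cc3)[C@@H](O[Si](C)(C)C(C)(C)C)C=C[C@H]2[C@H](O[Si](C)(C)C(C)(C)C)C14SCCCS4 | intermediate
19 | C15 alkyl diazene (C15 as CH2–N=NH) | C1C[C@]2(C)[C@@H](CN=N)[C@@H](O[Si](C)(C)C(C)(C)C)C=C[C@H]2[C@H](O[Si](C)(C)C(C)(C)C)C13SCCCS3 | intermediate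
20 | 3β,9α-bis(tert-butyldimethylsilyloxy)-8,8-(propane-1,3-diyldithio)-11,12,13-trinoreremophil-1-ene (4β,5β-dimethyl, 10α-H) | C1C[C@]2(C)[C@@H](C)[C@@H](O[Si](C)(C)C(C)(C)C)C=C[C@H]2[C@H](O[Si](C)(C)C(C)(C)C)C13SCCCS3 | intermediate
21 | 3β,9α-bis(tert-butyldimethylsilyloxy)-11,12,13-trinoreremophil-1-en-8-one | C1C[C@]2(C)[C@@H](C)[C@@H](O[Si](C)(C)C(C)(C)C)C=C[C@H]2[C@H](O[Si](C)(C)C(C)(C)C)C1=O | intermediate
22 | 3β,9α-bis(tert-butyldimethylsilyloxy)-11,12,13-trinoreremophilan-8-one | C1C[C@]2(C)[C@@H](C)[C@@H](O[Si](C)(C)C(C)(C)C)CC[C@H]2[C@H](O[Si](C)(C)C(C)(C)C)C1=O | intermediate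
23 | 2-bromopropene | CC(Br)=C | starting material
24 | lithium Δ7-enolate of 22 | C=1C[C@]2(C)[C@@H](C)[C@@H](O[Si](C)(C)C(C)(C)C)CC[C@H]2[C@H](O[Si](C)(C)C(C)(C)C)C=1O[Li] | intermediate
25 | 3β,9α-bis(tert-butyldimethylsilyloxy)eremophil-11-en-8-one (7α-isopropenyl) | C=C(C)[C@@H]1C[C@]2(C)[C@@H](C)[C@@H](O[Si](C)(C)C(C)(C)C)CC[C@H]2[C@H](O[Si](C)(C)C(C)(C)C)C1=O | intermediate
26 | 3β,9α-bis(tert-butyldimethylsilyloxy)eremophil-11-en-8α-ol | C=C(C)[C@@H]1C[C@]2(C)[C@@H](C)[C@@H](O[Si](C)(C)C(C)(C)C)CC[C@H]2[C@H](O[Si](C)(C)C(C)(C)C)[C@@H]1O | intermediate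
27 | eremophil-11-ene-3β,8α,9α-triol | C=C(C)[C@@H]1C[C@]2(C)[C@@H](C)[C@@H](O)CC[C@H]2[C@H](O)[C@@H]1O | intermediate
28 | hex-2-ynoic acid | CCCC#CC(O)=O | starting material
29 | 9-O-(hex-2-ynoyl)eremophil-11-ene-3β,8α,9α-triol | C=C(C)[C@@H]1C[C@]2(C)[C@@H](C)[C@@H](O)CC[C@H]2[C@H](OC(=O)C#CCCC)[C@@H]1O | intermediate
30 | 3α,9α-bis(hex-2-ynoyloxy)eremophil-11-en-8α-ol | C=C(C)[C@@H]1C[C@]2(C)[C@@H](C)[C@H](OC(=O)C#CCCC)CC[C@H]2[C@H](OC(=O)C#CCCC)[C@@H]1O | intermediate
31 | 3α,9α-bis[(2Z)-hex-2-enoyloxy]eremophil-11-en-8α-ol (CNP0420276.1) | C=C(C)[C@@H]1C[C@]2(C)[C@@H](C)[C@H](OC(=O)/C=C\CCC)CC[C@H]2[C@H](OC(=O)/C=C\CCC)[C@@H]1O | target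

## Step count and least certain steps

Total: 22 steps. Longest linear sequence: 21 steps (steps 1–3 and 5–22, from 1 to 31); step 4 is a one-step branch.

**Step 12 (key step).** The β,β-disubstituted enal may cycloadd so slowly that other processes compete: thermal E/Z isomerisation of the enal (which would scramble the C4/C5 relationship), loss of the dienol silyl group, or leakage through the tether-boat transition state to the cis-fused isomer. The fallback makes the same two bonds in two polar events in place of one pericyclic event. Setting out from 15, a catalytic silyl Lewis acid (Me3SiNTf2 made from HNTf2, with 2,6-di-tert-butylpyridine, CH2Cl2, −78 °C) should trigger a vinylogous Mukaiyama–Michael addition of C10 to C5. Mukaiyama aldol closure of the resulting C4 silyl enol ether onto the C3 silyloxocarbenium ion would follow. This should give 16 directly; any 3β-hydroxy aldehyde F1 formed by silyl loss would be re-silylated (TBSOTf, 2,6-lutidine), so the route is rejoined at 16. The relative configuration from a stepwise closure would have to be confirmed.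

**Step 8.** Facial discrimination may be poor if the catalyst does not read the dithianyl carbon as clearly larger than the dienyl arm. The push–pull dienone may also react sluggishly, which would let hydroboration of the enol ether compete. The fallback is resolution in place of asymmetric reduction. Setting out from racemic 10, esterification with (S)-O-methylmandelic acid (DCC, DMAP) would give two diastereomers separable by chromatography, the mandelate of the (1S)-carbinol F2 and the mandelate of the (1R)-carbinol F3, the latter being set aside. i-Bu2AlH would cleave both esters of F2 to the (S)-diol F4, and selective pivaloylation as in step 6 rejoins the route at 12.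

**Step 17.** Base-induced migration of the new alkene into conjugation, enolisation toward C9, or slow coupling of the hindered α-silyloxy enolate at palladium could each erode the step. The fallback is aldol, dehydration and deconjugation. Setting out from 22, the zinc enolate (LiN(i-Pr)2, then ZnCl2) would add to acetone to give the 7α-(2-hydroxypropan-2-yl) ketone F5. Dehydration with methyl N-(triethylammoniosulfonyl)carbamate would give the conjugated 7(11)-en-8-one F6. Kinetic γ-deprotonation (LiN(i-Pr)2, THF, −78 °C) to the lithium dienolate F7 and α-protonation with AcOH at −78 °C would rejoin the route at 25.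

**Step 20.** Site selectivity among three secondary hydroxyls may be incomplete, and acyl migration from O9 to O8 is possible. The fallback replaces steric discrimination by tin-mediated activation. Setting out from 27, Bu2SnO (toluene, azeotropic removal of water) would give the 8,9-O-dibutylstannylene acetal F8, which activates the equatorial O9 of the cis-diol. Hex-2-ynoyl chloride F9 (from 28 and oxalyl chloride) at 0 °C would then give 29.

**Step 21.** Activation of the axial C3 hydroxyl, which is syn-axial to the C5 methyl, may be slow. Anti-periplanar elimination toward C2 or C4, or reaction at the C8 hydroxyl, could then take over. The fallback separates activation from displacement. Setting out from 29, ClCH2SO2Cl and pyridine would give the 3β-chloromethanesulfonate F10. SN2 displacement with caesium hex-2-ynoate F11 (from 28 and Cs2CO3) and 18-crown-6 in toluene would rejoin the route at 30.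

## Further compounds

F1 | step 12 | 3β-hydroxy-9α-(tert-butyldimethylsilyloxy)-8,8-(propane-1,3-diyldithio)-11,12,13-trinoreremophil-1-en-15-al | C1C[C@]2(C)[C@@H](C=O)[C@@H](O)C=C[C@H]2[C@H](O[Si](C)(C)C(C)(C)C)C13SCCCS3
F2 | step 8 | (S)-O-methylmandelate of the (1S)-carbinol of 10 | CC(C)(C)C(=O)OC/C=C(\C)CCC1(SCCCS1)[C@@H](OC(=O)[C@@H](OC)c2ccccc2)/C=C/C=C/O[Si](C)(C)C(C)(C)C
F3 | step 8 | (S)-O-methylmandelate of the (1R)-carbinol of 10 | CC(C)(C)C(=O)OC/C=C(\C)CCC1(SCCCS1)[C@H](OC(=O)[C@@H](OC)c2ccccc2)/C=C/C=C/O[Si](C)(C)C(C)(C)C
F4 | step 8 | (1S,2E,4E)-5-[(tert-butyldimethylsilyl)oxy]-1-{2-[(3E)-5-hydroxy-3-methylpent-3-en-1-yl]-1,3-dithian-2-yl}penta-2,4-dien-1-ol | OC/C=C(\C)CCC1(SCCCS1)[C@@H](O)/C=C/C=C/O[Si](C)(C)C(C)(C)C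
F5 | step 17 | 3β,9α-bis(tert-butyldimethylsilyloxy)-11-hydroxyeremophilan-8-one (7α side chain) | CC(C)(O)[C@@H]1C[C@]2(C)[C@@H](C)[C@@H](O[Si](C)(C)C(C)(C)C)CC[C@H]2[C@H](O[Si](C)(C)C(C)(C)C)C1=O
F6 | step 17 | 3β,9α-bis(tert-butyldimethylsilyloxy)eremophil-7(11)-en-8-one | CC(C)=C1C[C@]2(C)[C@@H](C)[C@@H](O[Si](C)(C)C(C)(C)C)CC[C@H]2[C@H](O[Si](C)(C)C(C)(C)C)C1=O
F7 | step 17 | lithium 7,11-dienolate of F6 | C=C(C)C=1C[C@]2(C)[C@@H](C)[C@@H](O[Si](C)(C)C(C)(C)C)CC[C@H]2[C@H](O[Si](C)(C)C(C)(C)C)C=1O[Li]
F8 | step 20 | 8α,9α-O-dibutylstannylene acetal of 27 | C=C(C)[C@@H]1C[C@]2(C)[C@@H](C)[C@@H](O)CC[C@H]2[C@H](O[Sn](CCCC)(CCCC)O3)[C@@H]13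
F9 | step 20 | hex-2-ynoyl chloride | CCCC#CC(Cl)=O
F10 | step 21 | 3β-chloromethanesulfonate of 29 | C=C(C)[C@@H]1C[C@]2(C)[C@@H](C)[C@@H](OS(=O)(=O)CCl)CC[C@H]2[C@H](OC(=O)C#CCCC)[C@@H]1O
F11 | step 21 | caesium hex-2-ynoate | CCCC#CC(=O)[O-].[Cs+]
A1 | alternative 1 | 3-methyl-4-(2-methylallyl)cyclohex-2-enone (C10 as in the target) | CC1=CC(=O)CC[C@H]1CC(C)=C
A2 | alternative 1 | 2,3-dimethyl-4-(2-methylallyl)-3-vinylcyclohexanone | C=C[C@]1(C)[C@@H](C)C(=O)CC[C@H]1CC(C)=C
A3 | alternative 2 | ring A dialdehyde, 3α-silyloxy-8,9-seco-eremophil-11-ene-8,9-dial | C=C(C)[C@@H](C=O)C[C@]1(C)[C@@H](C)[C@H](O[Si](C)(C)C(C)(C)C)CC[C@H]1C=O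
A4 | alternative 2 | 3-O-silyl eremophil-11-ene-3α,8α,9α-triol | C=C(C)[C@@H]1C[C@]2(C)[C@@H](C)[C@H](O[Si](C)(C)C(C)(C)C)CC[C@H]2[C@H](O)[C@@H]1O
A5 | alternative 3 | ring A α-silyloxy aldehyde with C5 prenyl group, 3α,9α-bis(silyloxy)-7,8-seco-eremophil-7(11)-en-8-al | CC(C)=CC[C@]1(C)[C@@H](C)[C@H](O[Si](C)(C)C(C)(C)C)CC[C@H]1[C@H](O[Si](C)(C)C(C)(C)C)C=O
A6 | alternative 3 | 8-epi (8β) bis-silyl eremophilenetriol | C=C(C)[C@@H]1C[C@]2(C)[C@@H](C)[C@H](O[Si](C)(C)C(C)(C)C)CC[C@H]2[C@H](O[Si](C)(C)C(C)(C)C)[C@H]1O
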